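The dihydrofuran ring is closed through its C2–C3 bond: a rhodium carbene generated at the future C3 inserts into a C–H bond of the carbon that becomes C2. That carbon is the O1–CH2 of a 3,4,5-trimethoxybenzyl ether; it is benzylic, bonded to O1 and 1,5 to the carbene, so one operation closes ring B (O1–C2–C3–C3a–C7a) and sets C2 and C3. The precursor is methyl 2-diazo-2-[3-methoxy-4-(methoxymethoxy)-2-(3,4,5-trimethoxybenzyloxy)phenyl]acetate. Ester-to-methyl adjustment, Claisen transfer of an allyl group to C5, a reagent-controlled hydroxylative dearomatisation and O-methylation then turn aromatic ring A into the 5-allyl-5-methoxy dienone.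

Key step: step 6

Assumption: the senses of induction of the two chiral reagents (steps 6 and 14) are taken as written; should either deliver the opposite configuration, its mirror-image form is used with no other change.

Step 1
Reactants: 1 2-methoxyresorcinol (2-methoxybenzene-1,3-diol)
Product: 2 1-(2,4-dihydroxy-3-methoxyphenyl)ethan-1-one
Conditions: AcOH, BF3·OEt2 (promoter), 90 °C
Reagents that add atoms: acetic acid CC(=O)O
Why: Nencki-type Friedel–Crafts C-acylation occurs at the ring carbon ortho to one hydroxyl and para to the other (C4 and C6 are equivalent by symmetry), and the boron chelate of the resulting ortho-hydroxy ketone deactivates the ring against a second acylation.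

Step 2
Reactants: 2 1-(2,4-dihydroxy-3-methoxyphenyl)ethan-1-one
Product: 3 1-[2-hydroxy-3-methoxy-4-(methoxymethoxy)phenyl]ethan-1-one
Conditions: MOMCl (1.05 equiv), K2CO3, acetone, 0 °C to rt
Reagents that add atoms: chloromethyl methyl ether COCCl
Why: Williamson-type O-alkylation picks the 4-hydroxyl, which is the more acidic para-acyl phenol and is not tied up in the strong hydrogen bond that holds the 2-hydroxyl to the ketone.

Step 3
Reactants: 3 1-[2-hydroxy-3-methoxy-4-(methoxymethoxy)phenyl]ethan-1-one; 4 3,4,5-trimethoxybenzyl chloride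
Product: 5 1-[3-methoxy-4-(methoxymethoxy)-2-(3,4,5-trimethoxybenzyloxy)phenyl]ethan-1-one
Conditions: K2CO3, KI (cat.), DMF, 60 °C
Reagents that add atoms: none
Why: Williamson etherification of the remaining chelated phenol under warmer carbonate conditions with in situ Finkelstein activation of the benzylic chloride, the MOM acetal being stable to base.

Step 4
Reactants: 5 1-[3-methoxy-4-(methoxymethoxy)-2-(3,4,5-trimethoxybenzyloxy)phenyl]ethan-1-one
Product: 6 methyl 2-[3-methoxy-4-(methoxymethoxy)-2-(3,4,5-trimethoxybenzyloxy)phenyl]acetate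
Conditions: Tl(NO3)3·3H2O (1.1 equiv), MeOH–HC(OMe)3 1:1, rt, short reaction time
Reagents that add atoms: methanol CO
Why: Thallium(III)-mediated oxidative rearrangement of an aryl methyl ketone, in which oxythallation of the enol ether formed in methanol–orthoformate triggers a 1,2-shift of the electron-rich aryl group with loss of Tl(I) to give the methyl arylacetate; MOM aryl ethers tolerate these brief conditions in the related chalcone rearrangements.

Step 5
Reactants: 6 methyl 2-[3-methoxy-4-(methoxymethoxy)-2-(3,4,5-trimethoxybenzyloxy)phenyl]acetate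
Product: 7 methyl 2-diazo-2-[3-methoxy-4-(methoxymethoxy)-2-(3,4,5-trimethoxybenzyloxy)phenyl]acetate
Conditions: p-ABSA, DBU, MeCN, 0 °C to rt
Reagents that add atoms: 4-acetamidobenzenesulfonyl azide (p-ABSA) CC(=O)Nc1ccc(cc1)S(=O)(=O)N=[N+]=[N-]
Why: Regitz diazo transfer to the benzylic ester enolate generated by DBU, the standard entry to aryldiazoacetates.

Step 6
Reactants: 7 methyl 2-diazo-2-[3-methoxy-4-(methoxymethoxy)-2-(3,4,5-trimethoxybenzyloxy)phenyl]acetate
Product: 8 methyl (2S,3R)-7-methoxy-6-(methoxymethoxy)-2-(3,4,5-trimethoxyphenyl)-2,3-dihydrobenzofuran-3-carboxylate (cis)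
Conditions: Rh2(R-PTTL)4 (1 mol %), toluene, −60 °C, slow addition of 7
Reagents that add atoms: none
Why: Rh(II) extrudes N2 from 7 to give a donor/acceptor carbene on the future C3, which inserts into one hydrogen of the ortho O–CH2–aryl group through a concerted three-centre, hydride-transfer-like transition state, creating C2–C3. The closest known reaction type is the Rh(II)-carboxylate-catalysed enantioselective intramolecular 1,5 C–H insertion of ortho-benzyloxy aryldiazoacetates, which gives cis-2-aryl-2,3-dihydrobenzofuran-3-carboxylates. Ring B (O1, C2, C3, C3a, C7a) closes in the 1,5-insertion mode, the carbene carbon and the C–H carbon being joined through a five-membered cyclic transition state; no other C–H bond can be reached without a strained four- or seven-membered alternative. C2 is controlled by the chiral N-phthaloyl-tert-leucinate ligand shell, which discriminates the two enantiotopic benzylic hydrogens, and C3 by the kinetic preference of that transition state for the cis product, in which ester and aryl group lie on the same face. The step needs site selectivity over carbene dimerisation, attack on the aromatic rings and intermolecular insertion into the MOM group; it is secured by the double activation of the target C–H bond (α to O1 and benzylic to the electron-rich trimethoxyphenyl ring), its 1,5 relationship to the carbene and slow addition of 7 at low temperature.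

Step 7
Reactants: 8 methyl (2S,3R)-7-methoxy-6-(methoxymethoxy)-2-(3,4,5-trimethoxyphenyl)-2,3-dihydrobenzofuran-3-carboxylate
Product: 9 methyl (2S,3S)-7-methoxy-6-(methoxymethoxy)-2-(3,4,5-trimethoxyphenyl)-2,3-dihydrobenzofuran-3-carboxylate (trans)
Conditions: NaOMe (0.3 equiv), MeOH, 40 °C
Reagents that add atoms: none
Why: Methoxide equilibrates C3 through the ester enolate to the thermodynamically preferred trans isomer, in which the C2 aryl and C3 ester groups lie on opposite faces, while C2 carries no acidic hydrogen and keeps its configuration.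

Step 8
Reactants: 9 methyl (2S,3S)-7-methoxy-6-(methoxymethoxy)-2-(3,4,5-trimethoxyphenyl)-2,3-dihydrobenzofuran-3-carboxylate
Product: 10 [(2S,3R)-7-methoxy-6-(methoxymethoxy)-2-(3,4,5-trimethoxyphenyl)-2,3-dihydrobenzofuran-3-yl]methanol
Conditions: LiAlH4, THF, 0 °C
Reagents that add atoms: none
Why: Hydride reduction of the ester to the primary alcohol leaves the aryl ethers, the MOM acetal and both stereocentres untouched (the C3 descriptor changes only through CIP priorities).

Step 9
Reactants: 10 [(2S,3R)-7-methoxy-6-(methoxymethoxy)-2-(3,4,5-trimethoxyphenyl)-2,3-dihydrobenzofuran-3-yl]methanol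
Product: 11 [(2S,3R)-7-methoxy-6-(methoxymethoxy)-2-(3,4,5-trimethoxyphenyl)-2,3-dihydrobenzofuran-3-yl]methyl 4-methylbenzenesulfonate
Conditions: TsCl, Et3N, DMAP (cat.), CH2Cl2, 0 °C to rt
Reagents that add atoms: 4-toluenesulfonyl chloride Cc1ccc(cc1)S(Cl)(=O)=O
Why: Sulfonylation of the primary alcohol under standard amine/DMAP conditions converts it into a leaving group without touching C3.

Step 10
Reactants: 11 [(2S,3R)-7-methoxy-6-(methoxymethoxy)-2-(3,4,5-trimethoxyphenyl)-2,3-dihydrobenzofuran-3-yl]methyl 4-methylbenzenesulfonate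
Product: 12 (2S,3S)-7-methoxy-6-(methoxymethoxy)-3-methyl-2-(3,4,5-trimethoxyphenyl)-2,3-dihydrobenzofuran
Conditions: LiBHEt3, THF, 0 °C to rt
Reagents that add atoms: none
Why: SN2 displacement of the primary tosylate by the strongly nucleophilic triethylborohydride gives the C3 methyl group, direct hydride attack outrunning aryl participation so that ring size and C3 configuration are kept.

Step 11
Reactants: 12 (2S,3S)-7-methoxy-6-(methoxymethoxy)-3-methyl-2-(3,4,5-trimethoxyphenyl)-2,3-dihydrobenzofuran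
Product: 13 (2S,3S)-7-methoxy-3-methyl-2-(3,4,5-trimethoxyphenyl)-2,3-dihydrobenzofuran-6-ol
Conditions: 3 M HCl, MeOH, 45 °C
Reagents that add atoms: none
Why: Acid-catalysed transacetalisation removes the MOM group, and because the trans-dihydrobenzofuran is the thermodynamic isomer any reversible ionisation at benzylic C2 returns the same compound.

Step 12
Reactants: 13 (2S,3S)-7-methoxy-3-methyl-2-(3,4,5-trimethoxyphenyl)-2,3-dihydrobenzofuran-6-ol; 14 allyl bromide
Product: 15 (2S,3S)-6-(allyloxy)-7-methoxy-3-methyl-2-(3,4,5-trimethoxyphenyl)-2,3-dihydrobenzofuran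
Conditions: K2CO3, acetone, reflux
Reagents that add atoms: none
Why: Williamson O-allylation of the liberated phenol under mild carbonate conditions.

Step 13
Reactants: 15 (2S,3S)-6-(allyloxy)-7-methoxy-3-methyl-2-(3,4,5-trimethoxyphenyl)-2,3-dihydrobenzofuran
Product: 17 (2S,3S)-5-allyl-7-methoxy-3-methyl-2-(3,4,5-trimethoxyphenyl)-2,3-dihydrobenzofuran-6-ol, via Claisen ortho-dienone 16 (not isolated)
Conditions: PhNEt2, 190 °C, sealed tube
Reagents that add atoms: none
Why: Aromatic Claisen [3,3] rearrangement delivers the allyl group to C5, the only ortho carbon able to re-aromatise because C7 carries the methoxy group, and tautomerisation of the dienone gives the phenol.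

Step 14
Reactants: 17 (2S,3S)-5-allyl-7-methoxy-3-methyl-2-(3,4,5-trimethoxyphenyl)-2,3-dihydrobenzofuran-6-ol
Product: 18 (2S,3S,5R)-5-allyl-5-hydroxy-7-methoxy-3-methyl-2-(3,4,5-trimethoxyphenyl)-2,3-dihydrobenzofuran-6(5H)-one
Conditions: preformed (R)-2,2′-diiodyl-1,1′-binaphthyl (1.0 equiv), CH2Cl2, −40 °C to rt; aq NaHCO3
Reagents that add atoms: (R)-2,2′-diiodyl-1,1′-binaphthyl O=I(=O)c1ccc2ccccc2c1-c1c(I(=O)=O)ccc2ccccc12
Why: Hydroxylative phenol dearomatisation with a preformed chiral λ5-iodane, the reaction type that converts 2-alkylphenols into 6-alkyl-6-hydroxycyclohexa-2,4-dienones: the phenol binds to iodine and oxygen is passed intramolecularly to an ortho carbon (never to para C3a), C5 being preferred over C7 because it is para to O1 and unhindered whereas C7 is wedged between two oxygen-bearing carbons, and the axially chiral biaryl, not the remote C2/C3 centres, selects the C5 face that places OH syn to the C3 methyl group (5R).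

Step 15
Reactants: 18 (2S,3S,5R)-5-allyl-5-hydroxy-7-methoxy-3-methyl-2-(3,4,5-trimethoxyphenyl)-2,3-dihydrobenzofuran-6(5H)-one
Product: 19 (2S,3S,5R)-5-allyl-5,7-dimethoxy-3-methyl-2-(3,4,5-trimethoxyphenyl)-2,3-dihydrobenzofuran-6(5H)-one (CNP0080458.1)
Conditions: MeI (excess), Ag2O, 4 Å MS, MeCN, rt, dark
Reagents that add atoms: methyl iodide CI
Why: Purdie-type O-methylation with silver(I) oxide and methyl iodide alkylates the tertiary α-ketol under neutral conditions, so no free alkoxide is formed that could trigger an anionic oxy-Cope shift of the allyl group or an α-ketol rearrangement, and C5 is not touched.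

Compound list
1 | 2-methoxyresorcinol (2-methoxybenzene-1,3-diol) | COc1c(O)cccc1O | starting material
2 | 1-(2,4-dihydroxy-3-methoxyphenyl)ethan-1-one | CC(=O)c1ccc(O)c(OC)c1O | intermediate
3 | 1-[2-hydroxy-3-methoxy-4-(methoxymethoxy)phenyl]ethan-1-one | CC(=O)c1ccc(OCOC)c(OC)c1O | intermediate
4 | 3,4,5-trimethoxybenzyl chloride | COc1cc(CCl)cc(OC)c1OC | starting material
5 | 1-[3-methoxy-4-(methoxymethoxy)-2-(3,4,5-trimethoxybenzyloxy)phenyl]ethan-1-one | CC(=O)c1ccc(OCOC)c(OC)c1OCc1cc(OC)c(OC)c(OC)c1 | intermediate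
6 | methyl 2-[3-methoxy-4-(methoxymethoxy)-2-(3,4,5-trimethoxybenzyloxy)phenyl]acetate | COC(=O)Cc1ccc(OCOC)c(OC)c1OCc1cc(OC)c(OC)c(OC)c1 | intermediate
7 | methyl 2-diazo-2-[3-methoxy-4-(methoxymethoxy)-2-(3,4,5-trimethoxybenzyloxy)phenyl]acetate | COC(=O)C(=[N+]=[N-])c1ccc(OCOC)c(OC)c1OCc1cc(OC)c(OC)c(OC)c1 | intermediate
8 | methyl (2S,3R)-7-methoxy-6-(methoxymethoxy)-2-(3,4,5-trimethoxyphenyl)-2,3-dihydrobenzofuran-3-carboxylate (cis) | COCOc1ccc2c(c1OC)O[C@H](c1cc(OC)c(OC)c(OC)c1)[C@@H]2C(=O)OC | intermediate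
9 | methyl (2S,3S)-7-methoxy-6-(methoxymethoxy)-2-(3,4,5-trimethoxyphenyl)-2,3-dihydrobenzofuran-3-carboxylate (trans) | COCOc1ccc2c(c1OC)O[C@H](c1cc(OC)c(OC)c(OC)c1)[C@H]2C(=O)OC | intermediate
10 | [(2S,3R)-7-methoxy-6-(methoxymethoxy)-2-(3,4,5-trimethoxyphenyl)-2,3-dihydrobenzofuran-3-yl]methanol (trans) | COCOc1ccc2c(c1OC)O[C@H](c1cc(OC)c(OC)c(OC)c1)[C@H]2CO | intermediate
11 | [(2S,3R)-7-methoxy-6-(methoxymethoxy)-2-(3,4,5-trimethoxyphenyl)-2,3-dihydrobenzofuran-3-yl]methyl 4-methylbenzenesulfonate | COCOc1ccc2c(c1OC)O[C@H](c1cc(OC)c(OC)c(OC)c1)[C@H]2COS(=O)(=O)c1ccc(C)cc1 | intermediate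
12 | (2S,3S)-7-methoxy-6-(methoxymethoxy)-3-methyl-2-(3,4,5-trimethoxyphenyl)-2,3-dihydrobenzofuran | COCOc1ccc2c(c1OC)O[C@H](c1cc(OC)c(OC)c(OC)c1)[C@H]2C | intermediate
13 | (2S,3S)-7-methoxy-3-methyl-2-(3,4,5-trimethoxyphenyl)-2,3-dihydrobenzofuran-6-ol | Oc1ccc2c(c1OC)O[C@H](c1cc(OC)c(OC)c(OC)c1)[C@H]2C | intermediate
14 | allyl bromide | C=CCBr | starting material
15 | (2S,3S)-6-(allyloxy)-7-methoxy-3-methyl-2-(3,4,5-trimethoxyphenyl)-2,3-dihydrobenzofuran | C=CCOc1ccc2c(c1OC)O[C@H](c1cc(OC)c(OC)c(OC)c1)[C@H]2C | intermediate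
16 | (2S,3S)-5-allyl-7-methoxy-3-methyl-2-(3,4,5-trimethoxyphenyl)-2,3-dihydrobenzofuran-6(5H)-one (Claisen ortho-dienone, both C5 epimers, not isolated) | C=CCC1C=C2C(=C(OC)C1=O)O[C@H](c1cc(OC)c(OC)c(OC)c1)[C@H]2C | intermediate
17 | (2S,3S)-5-allyl-7-methoxy-3-methyl-2-(3,4,5-trimethoxyphenyl)-2,3-dihydrobenzofuran-6-ol | C=CCc1cc2c(c(OC)c1O)O[C@H](c1cc(OC)c(OC)c(OC)c1)[C@H]2C | intermediate
18 | (2S,3S,5R)-5-allyl-5-hydroxy-7-methoxy-3-methyl-2-(3,4,5-trimethoxyphenyl)-2,3-dihydrobenzofuran-6(5H)-one | C=CC[C@@]1(O)C=C2C(=C(OC)C1=O)O[C@H](c1cc(OC)c(OC)c(OC)c1)[C@H]2C | intermediate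
19 | (2S,3S,5R)-5-allyl-5,7-dimethoxy-3-methyl-2-(3,4,5-trimethoxyphenyl)-2,3-dihydrobenzofuran-6(5H)-one | C=CC[C@@]1(OC)C=C2C(=C(OC)C1=O)O[C@H](c1cc(OC)c(OC)c(OC)c1)[C@H]2C | target

Total step count: 15. Longest linear sequence: 15 steps (1 to 19); starting materials 4 and 14 enter at steps 3 and 12.

Steps most likely to fail

Risk 1 (step 14): oxygen may be delivered to C7 instead of C5, which would expel methanol and lead to the 6,7-quinone, or the reagent may discriminate poorly between the two faces at C5 because C2 and C3 are remote. The fallback forms the C5–O bond first and the C5–allyl bond second, and it leaves the route before O-allylation. It sets out from phenol 13, which is oxidised with Fremy's salt (KH2PO4 buffer, acetone–water, 0 °C; Teuber oxidation) to (2S,3S)-7-methoxy-3-methyl-2-(3,4,5-trimethoxyphenyl)-2,3-dihydrobenzofuran-5,6-dione F1. Para C3a is substituted, so oxidation should occur at C5, the only free ortho CH. Preformed allylindium sesquibromide (In, allyl bromide, DMF; then F1, −20 °C) should then add to the C5 carbonyl, since the C6 carbonyl is a vinylogous ester deactivated by O1. This gives 18 together with its C5 epimer, (2S,3S,5S)-5-allyl-5-hydroxy-7-methoxy-3-methyl-2-(3,4,5-trimethoxyphenyl)-2,3-dihydrobenzofuran-6(5H)-one F2. The price is that C5 is not controlled; the epimers are separated by chromatography and the route is rejoined at 18.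

Risk 2 (step 15): alkylation of the hindered tertiary α-ketol may be too slow, and any basic activation would start a [3,3] shift of the allyl group. The fallback uses that shift and sets out from 18. KHMDS/18-crown-6 (THF, −78 to 0 °C) triggers an anionic oxy-Cope rearrangement that moves the allyl group suprafacially from C5 to C3a. This gives the potassium enolate of (2S,3S,3aS)-3a-allyl-5-hydroxy-7-methoxy-3-methyl-2-(3,4,5-trimethoxyphenyl)-3,3a-dihydrobenzofuran-6(2H)-one F3, which is O-methylated in the same flask with dimethyl sulfate, an easy enolate alkylation. The product is (2S,3S,3aS)-3a-allyl-5,7-dimethoxy-3-methyl-2-(3,4,5-trimethoxyphenyl)-3,3a-dihydrobenzofuran-6(2H)-one F4. Gentle heating (toluene, reflux, monitored to stop before retro-Claisen aromatisation) should effect the Cope shift that links 3a-allyl and 5-allyl-5-methoxy dienones of this family. The allyl group returns to C5 on the face it left, and the route is rejoined at 19.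

Risk 3 (step 6): the catalyst may not distinguish the two enantiotopic O–CH2 hydrogens well enough, or carbene dimerisation may compete. The fallback adds substrate control and sets out from ester 6:
- LiOH (THF–H2O) gives 2-[3-methoxy-4-(methoxymethoxy)-2-(3,4,5-trimethoxybenzyloxy)phenyl]acetic acid F5.
- DCC/DMAP coupling with (S)-2-hydroxy-1-(pyrrolidin-1-yl)propan-1-one gives (S)-1-oxo-1-(pyrrolidin-1-yl)propan-2-yl 2-[3-methoxy-4-(methoxymethoxy)-2-(3,4,5-trimethoxybenzyloxy)phenyl]acetate F6.
- Diazo transfer (p-ABSA, DBU) gives (S)-1-oxo-1-(pyrrolidin-1-yl)propan-2-yl 2-diazo-2-[3-methoxy-4-(methoxymethoxy)-2-(3,4,5-trimethoxybenzyloxy)phenyl]acetate F7.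
- The Rh2(DOSP)4 enantiomer that reinforces the auxiliary (CH2Cl2, rt) effects the same 1,5-insertion under matched auxiliary/catalyst control, with the auxiliary antipode chosen for the 2S series. The product is (S)-1-oxo-1-(pyrrolidin-1-yl)propan-2-yl (2S,3S)-7-methoxy-6-(methoxymethoxy)-2-(3,4,5-trimethoxyphenyl)-2,3-dihydrobenzofuran-3-carboxylate F8; either C3 epimer serves.
- NaOMe/MeOH transesterifies and equilibrates C3, and the route is rejoined at trans ester 9.

Further compounds
F1 | step 14 | (2S,3S)-7-methoxy-3-methyl-2-(3,4,5-trimethoxyphenyl)-2,3-dihydrobenzofuran-5,6-dione | O=C1C=C2C(=C(OC)C1=O)O[C@H](c1cc(OC)c(OC)c(OC)c1)[C@H]2C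
F2 | step 14 | (2S,3S,5S)-5-allyl-5-hydroxy-7-methoxy-3-methyl-2-(3,4,5-trimethoxyphenyl)-2,3-dihydrobenzofuran-6(5H)-one | C=CC[C@]1(O)C=C2C(=C(OC)C1=O)O[C@H](c1cc(OC)c(OC)c(OC)c1)[C@H]2C
F3 | step 15 | (2S,3S,3aS)-3a-allyl-5-hydroxy-7-methoxy-3-methyl-2-(3,4,5-trimethoxyphenyl)-3,3a-dihydrobenzofuran-6(2H)-one (formed as its potassium enolate) | C=CC[C@]12C=C(O)C(=O)C(OC)=C1O[C@H](c1cc(OC)c(OC)c(OC)c1)[C@H]2C
F4 | step 15 | (2S,3S,3aS)-3a-allyl-5,7-dimethoxy-3-methyl-2-(3,4,5-trimethoxyphenyl)-3,3a-dihydrobenzofuran-6(2H)-one | C=CC[C@]12C=C(OC)C(=O)C(OC)=C1O[C@H](c1cc(OC)c(OC)c(OC)c1)[C@H]2C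
F5 | step 6 | 2-[3-methoxy-4-(methoxymethoxy)-2-(3,4,5-trimethoxybenzyloxy)phenyl]acetic acid | OC(=O)Cc1ccc(OCOC)c(OC)c1OCc1cc(OC)c(OC)c(OC)c1
F6 | step 6 | (S)-1-oxo-1-(pyrrolidin-1-yl)propan-2-yl 2-[3-methoxy-4-(methoxymethoxy)-2-(3,4,5-trimethoxybenzyloxy)phenyl]acetate | C[C@H](OC(=O)Cc1ccc(OCOC)c(OC)c1OCc1cc(OC)c(OC)c(OC)c1)C(=O)N1CCCC1
F7 | step 6 | (S)-1-oxo-1-(pyrrolidin-1-yl)propan-2-yl 2-diazo-2-[3-methoxy-4-(methoxymethoxy)-2-(3,4,5-trimethoxybenzyloxy)phenyl]acetate | C[C@H](OC(=O)C(=[N+]=[N-])c1ccc(OCOC)c(OC)c1OCc1cc(OC)c(OC)c(OC)c1)C(=O)N1CCCC1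
F8 | step 6 | (S)-1-oxo-1-(pyrrolidin-1-yl)propan-2-yl (2S,3S)-7-methoxy-6-(methoxymethoxy)-2-(3,4,5-trimethoxyphenyl)-2,3-dihydrobenzofuran-3-carboxylate | COCOc1ccc2c(c1OC)O[C@H](c1cc(OC)c(OC)c(OC)c1)[C@H]2C(=O)O[C@@H](C)C(=O)N1CCCC1
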